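(The numbers in the tables are simulated with constants of no real substance; noise was put on by code.)

You have no rate constants for this flask, so start from the one constant the charges give, the balance of G, the limiting reagent: c(G) is 0.0120 M against 0.020 M of c(Q). If each J costs one G, J stops at the G ceiling, the G charged as a percentage of the Q charged: 60.0%.

| setting | Friday's | Saturday's | flask |
|---|---|---|---|
| Q | 0.020 M | 0.013 M | 0.020 M |
| G | 0.60 equiv | 0.60 equiv | 0.600 equiv |
| E | 5 mol% | 5 mol% | 5 mol% |
| remark | the very flask that is asked about, followed so far | run made earlier |  |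
| time |  |  | 8.0 min |

- Friday's (time / s: Q / %, J / %): 10.0: 56, 31; 15.0: 40, 42; 25.0: 21, 60; 40.0: 23, 63; 60.0: 20, 58; 80.0: 24, 59; 90.0: 21, 56
- Saturday's (time / min: Q / %, J / %): 0.167: 52, 25; 0.500: 25, 57; 0.833: 21, 62; 1.33: 23, 62; 2.00: 21, 61; 2.50: 25, 60; 3.00: 27, 60

(each reading ± 2 percentage points)

- the numbers in the tables scatter by 2 percentage points (one standard deviation)
- what has gone from Q into another species counts as reacted, even if it can come back

- how much of the Q has reacted by 8.0 min
- how much J there is at 8.0 min, in percent of the Q charged

Climb the ladder in Friday's run, starting from its first reading. At 10.0 s, J already reads 31%. By 25.0 s it reads 60%, at the ceiling, and Q reads 21% and stays near there to the last reading. The asked 8.0 min lies far later than that rung. On a later rung, Saturday's Q reads 21% and then 27% between 2.00 min and 3.00 min, while its J reads 61% and then 60%, so any creep barely clears the scatter.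

My own reckoning puts J on the ceiling at 8.0 min. Taking Q as the mean of the last reading of Friday's run and that of Saturday's run, 24.0%, I get a conversion of 76.0% and estimate that 16 percentage points of the Q charged sits in something unseen.

The forecast gives 73% conversion and 58% J, reasoning that "J is therefore capped by G". Its conversion lies below mine.

The flask gives 76.1% conversion and 59.9% J, and both forecast values hold within the tolerance.

    Q + E ⇌ Q.E (K = 140 L mol⁻¹, k = 1300 L mol⁻¹ s⁻¹)
    Q ⇌ X (K = 0.490, k = 0.0210 s⁻¹)
    G.D → E + J (k = 4.80 s⁻¹)
    Q.E ⇌ D (K = 12.0, k = 1.10 s⁻¹)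
    G → Z (k = 1.60 × 10⁻⁴ s⁻¹)
    G + D → G.D (k = 7200 L mol⁻¹ s⁻¹)

At 8.00 min the asked flask has G at 0% of its charge and J at 59.9%, on the ceiling. Cut G to 0.240 equiv and the ceiling becomes 24.0%. That neighbour flask, at 8.00 min, has G at 0% of its charge and J at 24.0%, again on its ceiling. Q there stands at 47.8% and X at 23.4%, and the neighbour's conversion is 52.2%.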